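**Plan**

Ring A is the 1,3,5-trisubstituted ring (OH, ether O, chain). Ring B is the ring with two hydroxyls, the ether O on C1 and the chain on C4. The target has no stereocentre and no stereogenic double bond, so no stereochemistry has to be set.
Retrosynthesis cuts, in order: (a) the three O–CH3 bonds of a trimethyl ether; (b) the ring B C4–CH2 bond of the 22-membered ring, as aryl bromide plus terminal vinyl group; (c) the ether O–ring A bond; (d) the ring A–CH2 bond.
Enabling feature: the bridge is an unbranched (CH2)14 whose two end carbons sit on sp2 carbons. The ring B end is C4, para to the ether oxygen on C1 and flanked only by C3–H and C5–H. Both aryl–CH2 bonds can therefore come from the two vinyl groups of one C14 diene by hydroboration and sp2–sp3 coupling, leaving no functional group in the chain.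
Forward: the diene is joined to ring A (step 1), ring A becomes a boronic acid (step 2), the diaryl ether is made with the symmetric, pre-brominated ring B phenol (step 3), the macrocycle is closed at ring B C4–CH2 (step 4), and the ethers are cleaved (step 5).

Key step: step 4

Remark: compounds 1, 2 and 8 are taken as catalogue chemicals.

**Route**

Step 1
Reactants: 1 tetradeca-1,13-diene; 2 1-bromo-3-iodo-5-methoxybenzene
Product: 4 1-bromo-3-methoxy-5-(tetradec-13-en-1-yl)benzene, via 9-(tetradec-13-en-1-yl)-9-borabicyclo[3.3.1]nonane 3 (not isolated)
Conditions: 1 (4 equiv), 9-BBN (1.0 equiv), THF, 0 °C to rt; then 2 (1.1 equiv), Pd(dppf)Cl2 (3 mol %), aq. K3PO4, DMF, rt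
Reagents that add atoms: none
Why: Anti-Markovnikov hydroboration of one vinyl group by 9-BBN (excess diene keeps the second vinyl group free) is followed by B-alkyl Suzuki–Miyaura coupling, in which zerovalent palladium inserts into the C–I bond of 2 at room temperature far faster than into its C–Br bond, so the mono-alkylated bromide should result.

Step 2
Reactants: 4 1-bromo-3-methoxy-5-(tetradec-13-en-1-yl)benzene
Product: 7 [3-methoxy-5-(tetradec-13-en-1-yl)phenyl]boronic acid, via aryllithium 5 (not isolated), via lithium aryl(triisopropoxy)borate 6 (not isolated)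
Conditions: B(OiPr)3 (1.5 equiv), n-BuLi (1.2 equiv), THF/toluene, −78 °C; then aq. HCl, rt
Reagents that add atoms: triisopropyl borate CC(C)OB(OC(C)C)OC(C)C; water O
Why: Bromine–lithium exchange at −78 °C is faster than any reaction of n-BuLi with the anisole or the alkene, the aryllithium is trapped at once by the borate already in the flask (in situ quench borylation), and acid hydrolysis then frees the boronic acid.

Step 3
Reactants: 7 [3-methoxy-5-(tetradec-13-en-1-yl)phenyl]boronic acid; 8 4-bromo-2,6-dimethoxyphenol
Product: 9 5-bromo-1,3-dimethoxy-2-[3-methoxy-5-(tetradec-13-en-1-yl)phenoxy]benzene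
Conditions: 7 (1.5 equiv), Cu(OAc)2 (2 equiv), pyridine (5 equiv), 4 Å molecular sieves, CH2Cl2, open to air, rt
Reagents that add atoms: none
Why: In this Chan–Lam oxidative C–O coupling the aryl group passes from boron to divalent copper and is reductively eliminated with the phenoxide from a trivalent copper intermediate at room temperature, conditions under which the C–Br bond of 8 and the terminal alkene are inert and 2,6-disubstituted phenols are known partners.

Step 4
Reactants: 9 5-bromo-1,3-dimethoxy-2-[3-methoxy-5-(tetradec-13-en-1-yl)phenoxy]benzene
Product: 11 tri-O-methylrobustol, via B-alkyl-9-BBN adduct 10 (not isolated)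
Conditions: 9-BBN (1.5 equiv), THF, 0 °C to rt; then syringe-pump addition over 12 h to Pd(dppf)Cl2 (15 mol %), AsPh3 (30 mol %), Cs2CO3 (3 equiv), DMF/THF/H2O, 60 °C, final 2 mM
Reagents that add atoms: none
Why: 9-BBN adds anti-Markovnikov to the only C=C of 9 to give the primary alkylborane 10; zerovalent palladium (from Pd(dppf)Cl2) then inserts into the C–Br bond at ring B C4, the base-activated borane transfers its primary alkyl group to palladium, and reductive elimination forges the ring B C4–CH2 bond. The closest known reaction type is the B-alkyl Suzuki–Miyaura macrocyclization of ω-alkenyl aryl or vinyl halides, used to close large carbocycles and cyclophanes. The 22-membered oxa-cyclophane ring is closed by C(sp2)–C(sp3) reductive elimination from a 23-membered aryl(alkyl)palladium chelate, a contraction by one atom with expulsion of the metal; both termini are ring members, so no exo or endo alternative arises. No stereocentre is formed. The step needs intra- over intermolecular coupling, secured by slow addition to high dilution, and reductive elimination faster than β-hydride elimination, secured by the wide bite angle of dppf with AsPh3; it also needs transfer of the primary chain and not a bicyclic B–C bond, which 9-BBN ensures, and an accessible C–Br bond, which ring B provides because C4 is flanked only by C3–H and C5–H.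

Step 5
Reactants: 11 tri-O-methylrobustol
Product: 13 robustol, via tris(dibromoboryl) ether 12 (not isolated)
Conditions: BBr3 (6 equiv), CH2Cl2, −78 °C to rt; then ice-water
Reagents that add atoms: none
Why: In this Lewis acid-mediated aryl methyl ether cleavage BBr3 coordinates each methoxy oxygen and bromide removes the methyl group by SN2 attack, the diaryl ether has no sp3 carbon to attack and should survive, and aqueous work-up hydrolyses the aryloxyboron species to the three phenols.

**Compound list**

1 | tetradeca-1,13-diene | C=CCCCCCCCCCCCC=C | starting material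
2 | 1-bromo-3-iodo-5-methoxybenzene | Ic1cc(Br)cc(OC)c1 | starting material
3 | 9-(tetradec-13-en-1-yl)-9-borabicyclo[3.3.1]nonane | C=CCCCCCCCCCCCCB1C2CCCC1CCC2 | intermediate (not isolated)
4 | 1-bromo-3-methoxy-5-(tetradec-13-en-1-yl)benzene | COc1cc(Br)cc(CCCCCCCCCCCCC=C)c1 | intermediate
5 | [3-methoxy-5-(tetradec-13-en-1-yl)phenyl]lithium | [Li]c1cc(OC)cc(CCCCCCCCCCCCC=C)c1 | intermediate (not isolated)
6 | lithium triisopropoxy[3-methoxy-5-(tetradec-13-en-1-yl)phenyl]borate | [Li+].CC(C)O[B-](OC(C)C)(OC(C)C)c1cc(OC)cc(CCCCCCCCCCCCC=C)c1 | intermediate (not isolated)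
7 | [3-methoxy-5-(tetradec-13-en-1-yl)phenyl]boronic acid | OB(O)c1cc(OC)cc(CCCCCCCCCCCCC=C)c1 | intermediate
8 | 4-bromo-2,6-dimethoxyphenol | COc1cc(Br)cc(OC)c1O | starting material
9 | 5-bromo-1,3-dimethoxy-2-[3-methoxy-5-(tetradec-13-en-1-yl)phenoxy]benzene | COc1cc(CCCCCCCCCCCCC=C)cc(Oc2c(OC)cc(Br)cc2OC)c1 | intermediate
10 | 9-{14-[3-(4-bromo-2,6-dimethoxyphenoxy)-5-methoxyphenyl]tetradecyl}-9-borabicyclo[3.3.1]nonane | COc1cc(CCCCCCCCCCCCCCB2C3CCCC2CCC3)cc(Oc2c(OC)cc(Br)cc2OC)c1 | intermediate (not isolated)
11 | tri-O-methylrobustol: 22-membered ring in which the oxygen on C1 of ring A (5-methoxy-1,3-phenylene) is bonded to C1 of ring B (2,6-dimethoxy-1,4-phenylene) and a (CH2)14 chain joins ring A C3 to ring B C4 | COc1cc2cc(c1)Oc1c(OC)cc(cc1OC)CCCCCCCCCCCCCC2 | intermediate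
12 | tris(O-dibromoboryl)robustol (each of the three phenolic oxygens carries BBr2) | BrB(Br)Oc1cc2cc(c1)Oc1c(OB(Br)Br)cc(cc1OB(Br)Br)CCCCCCCCCCCCCC2 | intermediate (not isolated)
13 | robustol | Oc1cc2cc(c1)Oc1c(O)cc(cc1O)CCCCCCCCCCCCCC2 | target

**Count**

Total steps: 5. Longest linear sequence: 5 steps (from 1 or 2 to 13).

**Steps most likely to fail**

Step 4. The risk is intermolecular coupling to oligomers, together with loss of the borane by protodeboronation or β-hydride elimination before the ring closes. The fallback moves the ring closure to a C=C bond. It sets out from 9: Suzuki–Miyaura vinylation of the ring B bromide with potassium vinyltrifluoroborate (Pd(dppf)Cl2, Et3N, n-PrOH, 90 °C) should give 5-ethenyl-1,3-dimethoxy-2-[3-methoxy-5-(tetradec-13-en-1-yl)phenoxy]benzene F1. Ring-closing metathesis with second-generation Grubbs catalyst (CH2Cl2, 40 °C, 1 mM) should then give, with loss of ethene, didehydro-tri-O-methylrobustol F2, which has a C=C between the bridge carbon on ring B C4 and its neighbour (E or Z, E drawn). Hydrogenation (H2, Pd/C, EtOAc) erases the alkene geometry and comes back to the route at 11.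

Step 3. The risk is slow C–O coupling of the di-ortho-substituted phenol while the boronic acid is consumed by protodeboronation, oxidative hydroxylation or homocoupling. The fallback replaces the oxidative coupling by an Ullmann ether synthesis on an aryl iodide. It sets out from 4: an aromatic Finkelstein reaction (NaI, CuI 5 mol %, trans-N,N'-dimethylcyclohexane-1,2-diamine, dioxane, 110 °C) should give 1-iodo-3-methoxy-5-(tetradec-13-en-1-yl)benzene F3. Coupling of this iodide with 8 (CuI 10 mol %, picolinic acid, K3PO4, DMSO, 80 °C) should favour the C–I bond over the C–Br bonds, that of 8 being deactivated by its para phenoxide. It comes back to the route at 9.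

Step 1. The risk is statistical hydroboration at both ends of the diene and carry-over of the diene and bis-borane into the coupling, giving mixtures that are hard to separate. The fallback uses a purified monofunctional C14 unit and an organozinc coupling. It sets out from 1: hydroboration with a deficit of 9-BBN and oxidation (NaOH, H2O2) should give tetradec-13-en-1-ol F4, separable from diene and diol by chromatography. Iodination (I2, PPh3, imidazole, CH2Cl2) gives 14-iodotetradec-1-ene F5, and zinc insertion (Zn dust, LiCl, THF) gives (tetradec-13-en-1-yl)zinc iodide F6. Negishi coupling of this zinc reagent with 2 at its C–I bond (Pd(dppf)Cl2, THF, rt) comes back to the route at 4.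

**Further compounds**

F1 | step 4 | 5-ethenyl-1,3-dimethoxy-2-[3-methoxy-5-(tetradec-13-en-1-yl)phenoxy]benzene | COc1cc(CCCCCCCCCCCCC=C)cc(Oc2c(OC)cc(C=C)cc2OC)c1
F2 | step 4 | didehydro-tri-O-methylrobustol (C=C between the bridge carbon on ring B C4 and its neighbour, E drawn) | COc1cc2cc(c1)Oc1c(OC)cc(cc1OC)/C=C/CCCCCCCCCCCC2
F3 | step 3 | 1-iodo-3-methoxy-5-(tetradec-13-en-1-yl)benzene | Ic1cc(OC)cc(CCCCCCCCCCCCC=C)c1
F4 | step 1 | tetradec-13-en-1-ol | OCCCCCCCCCCCCC=C
F5 | step 1 | 14-iodotetradec-1-ene | ICCCCCCCCCCCCC=C
F6 | step 1 | (tetradec-13-en-1-yl)zinc iodide | I[Zn]CCCCCCCCCCCCC=C
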